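**Retrosynthetic overview**
1. δ‑Tocopherol (6) ⇐ hydrogenation of the C3=C4 bond of (2R)‑3,4‑dehydro‑δ‑tocopherol (5).
2. 5 ⇐ catalytic asymmetric isomerisation of 2‑methyl‑6‑phytyl‑1,4‑benzoquinone (4): vinylogous enolisation to a vinyl ortho‑quinone methide, then oxa‑6π closure. This forms the pyran ring and sets C2.
3. 4 ⇐ oxidative dearomatisation (para‑oxygenation) of 2‑methyl‑6‑phytylphenol (3), which installs the future C6–OH and unlocks the cyclisation.
4. 3 ⇐ ortho‑C‑phytylation of o‑cresol (1) with natural phytol (2). Phytol supplies C2, C3, C4, the 2‑methyl, the whole side chain and both 4'R/8'R centres.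
5. Ring order: the benzene ring comes from o‑cresol (dearomatised to the quinone, then re‑aromatised); the pyran ring is closed last.

Assumptions: natural (2E,7R,11R)‑phytol (≥95 % E) is taken as commercially available. The catalyst antipode that gives 2R in step 3 must be fixed by one screening run.

**Step 1**
Reactants: 1, o‑cresol (2‑methylphenol, 3 equiv); 2, (2E,7R,11R)‑phytol
Product: 3, 2‑methyl‑6‑[(2E,7R,11R)‑3,7,11,15‑tetramethylhexadec‑2‑en‑1‑yl]phenol
Conditions: acidic Al2O3, 1,2‑dichloroethane, reflux, 24 h
Reagents that add atoms: none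
Why: Alumina‑templated dehydrative Friedel–Crafts allylation delivers the primary allyl terminus to the only free ortho position of the surface‑bound phenol, largely retaining the E alkene and leaving 7R/11R untouched; no new stereocentre.

**Step 2**
Reactants: 3, 2‑methyl‑6‑phytylphenol
Product: 4, 2‑methyl‑6‑[(2E,7R,11R)‑3,7,11,15‑tetramethylhexadec‑2‑en‑1‑yl]cyclohexa‑2,5‑diene‑1,4‑dione
Conditions: O2 (1 atm), Co(salen) (salcomine, 10 mol %), DMF, rt, dark; neutral work‑up (no basic alumina)
Reagents that add atoms: dioxygen, O=O
Why: Salcomine‑catalysed para‑oxygenation of a 2,6‑dialkylphenol (oxidative dearomatisation to the p‑benzoquinone) introduces the oxygen that becomes C6–OH; the isolated trisubstituted alkene and remote stereocentres are inert.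

**Step 3**
Reactants: 4, 2‑methyl‑6‑phytyl‑1,4‑benzoquinone
Product: 5, (2R)‑2,8‑dimethyl‑2‑[(4R,8R)‑4,8,12‑trimethyltridecyl]‑2H‑chromen‑6‑ol
Conditions: 3,3'‑bis(2,4,6‑triisopropylphenyl)‑H8‑BINOL N‑triflylphosphoramide (5–10 mol %) of the required handedness, toluene, 4 Å MS, 0 °C → rt, Ar, dark
Reagents that add atoms: none
Why: Proposed new method: the chiral acid protonates the C4 carbonyl and its anion removes the allylic CH2 proton γ to that carbonyl, giving the 4‑hydroxy vinyl ortho‑quinone methide, which stays ion‑paired with the catalyst at O1 and undergoes disrotatory oxa‑6π closure (O1 to the Me,alkyl‑substituted alkene carbon); because the alkene is E‑defined, C2 is decided only by which helical (P or M) transition state fits the catalyst pocket, and the closest known reactions are the chiral N‑triflylphosphoramide‑catalysed cyclisation of o‑hydroxyaryl allylic alcohols to 2,2‑disubstituted 2H‑chromenes via chiral contact ion pairs and the racemic base‑ or alumina‑mediated prenylquinone → chromenol isomerisation.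

**Step 4**
Reactants: 5, (2R)‑3,4‑dehydro‑δ‑tocopherol (used directly, under Ar)
Product: 6, (2R,4'R,8'R)‑δ‑tocopherol
Conditions: H2 (1 atm), 5 % Pd/C, EtOAc, rt
Reagents that add atoms: none
Why: Heterogeneous catalytic hydrogenation of the styrenyl C3=C4 bond of a 2,2‑dialkyl‑2H‑chromene; no new stereocentre is formed, and the quaternary C2 and the chain centres cannot epimerise.

**Compound list**
1 | o‑cresol | Cc1ccccc1O | starting material
2 | (2E,7R,11R)‑phytol | OC/C=C(\C)CCC[C@H](C)CCC[C@H](C)CCCC(C)C | starting material
3 | 2‑methyl‑6‑[(2E,7R,11R)‑phytyl]phenol | Cc1cccc(C/C=C(\C)CCC[C@H](C)CCC[C@H](C)CCCC(C)C)c1O | intermediate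
4 | 2‑methyl‑6‑[(2E,7R,11R)‑phytyl]‑1,4‑benzoquinone | CC1=CC(=O)C=C(C/C=C(\C)CCC[C@H](C)CCC[C@H](C)CCCC(C)C)C1=O | intermediate
5 | (2R)‑2,8‑dimethyl‑2‑[(4R,8R)‑4,8,12‑trimethyltridecyl]‑2H‑chromen‑6‑ol | Cc1cc(O)cc2c1O[C@](C)(CCC[C@H](C)CCC[C@H](C)CCCC(C)C)C=C2 | intermediate
6 | (2R,4'R,8'R)‑δ‑tocopherol | Cc1cc(O)cc2c1O[C@](C)(CCC[C@H](C)CCC[C@H](C)CCCC(C)C)CC2 | target

**Totals**
Total steps: 4. Longest linear sequence: 4.

**Steps most likely to fail, with fallbacks**
1. Step 3 (unprecedented enantiocontrol; competing enolisation toward the ring methyl and quinone methide oligomers). Fallback: drop the 6π closure. Reduce 4 with Na2S2O4 to 2‑methyl‑6‑phytylhydroquinone and close the ring by enantioselective alkene protonation/hydroalkoxylation, using recombinant tocopherol cyclase (the natural 2R‑selective reaction) or a confined chiral Brønsted acid. This gives 6 directly and makes step 4 unnecessary.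
2. Step 1 (partial E/Z scrambling through the allyl cation, bis‑allylation, some chroman formation). Fallback: form the aryl–C bond by SN2 coupling instead. MOM‑protect 2‑bromo‑6‑methylphenol, do Br/Li exchange, convert to the cuprate, couple with (E)‑phytyl bromide (from 2, PBr3), then remove MOM with acid.
3. Step 2 (diphenoquinone C–C coupling or over‑oxidation). Fallback: carry the para oxygen from the start. Use 4‑methoxy‑2‑methylphenol in step 1 and convert the resulting p‑methoxyphenol to 4 by CAN oxidative demethylation.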